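All runs are simulated with constants of no real substance; noise was put on by code.

E, charged against 1.50 equiv of L, is the limiting reagent, so I keep the ledger in moles of E: each mole stands as E, D or G, with G counted in all its forms.

| flask | E | L | temperature | remark | time |
|---|---|---|---|---|---|
| amber | 0.025 M | 1.5 equiv | 25 °C | run made earlier |  |
| blue | 0.038 M | 1.5 equiv | 36 °C | run made earlier |  |
| winter | 0.050 M | 1.50 equiv |  | at 20 °C until 12 h, from then on at 40 °C | 25 h |
| autumn | 0.050 M | 1.50 equiv | 40 °C |  | 25 h |
| dusk | 0.050 M | 1.50 equiv | 20 °C |  | 25 h |

| run | time / h | D / % | G / % |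
|---|---|---|---|
| amber | 3.00 | 10.8 | 0.3 |
| amber | 5.00 | 17.4 | 0.8 |
| amber | 8.00 | 28.0 | 0 |
| amber | 15.0 | 44.7 | 0.8 |
| amber | 30.0 | 67.1 | 1.5 |
| blue | 1.33 | 18.3 | 0 |
| blue | 4.00 | 44.5 | 2.3 |
| blue | 8.00 | 66.6 | 4.0 |
| blue | 10.0 | 72.7 | 5.2 |
| blue | 15.0 | 76.5 | 13.3 |

(standard deviation of a reading: 0.5 percentage points)

- the flask with the highest amount of D, in percent of the E charged ("all alike" if they lie within 1.5 percentage points) (winter / autumn / dusk / all alike)
- final D, as a percentage of the E charged, in winter
- final D, as a percentage of the E charged, in autumn
- final D, as a percentage of the E charged, in dusk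

- the analysis behind the earlier runs scatters by 0.5 percentage points, standard deviation
- a reading or a percentage of G counts all its forms, free or not

I work in powers of ten. Let the decade rate a be the number of powers of ten by which E falls per hour: the common logarithm of the fraction of E left, sign changed, divided by the time. E left is what remains once D and G are booked. The amber run at 30.0 h leaves 31.4%, so a reads 0.0168 /h. The blue run at 15.0 h leaves 10.2%, so a reads 0.0661 /h, and at 4.00 h it reads 0.0685 /h, so I treat the loss of E as first order. The two runs differ in concentration as well, but a first-order a carries no concentration, so I read the step from amber to blue as one of temperature: the logarithm of a climbs 0.0542 /K. Along that line I reckon a as 0.109 /h at 40 °C and 0.00899 /h at 20 °C; the second is the quantity I carry, the decade rate of the cool flask.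

While E falls first order, decades add over the stages of a flask. By my reckoning dusk spends 0.225 decades and keeps E at 59.6%. Winter spends 1.52 and keeps 3.00%. Autumn spends 2.72 and keeps 0.190%. D and G together hold the rest: 40.4% in dusk, 97.0% in winter, 99.8% in autumn. The G entry I cannot close from the runs; it reads 1.5% in amber and 13.3% in blue at their last readings. So I book dusk's rest as D, and I name winter as the flask with the most D, because its rest is larger than dusk's and it has 13.0 h at 40 °C, less than autumn's 25 h.

The forecast names dusk, with 10% in winter, 3% in autumn and 40% in dusk, on the ground that “G should take off within hours, so autumn's D is largely consumed by 25 h”.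

The flasks give D of 68.9% in winter, 45.6% in autumn and 40.0% in dusk, so winter holds more than the others.

    E → D (k = 0.240 /h, Ea = 93.0 kJ/mol)
    L → Q (k = 0.0800 /h, Ea = 103 kJ/mol)
    D + Q → G (k = 1.20 /M/h, Ea = 61.0 kJ/mol)
    L + G ⇌ X, settled at all times (K = 23.0 /M, ΔH = −12.0 kJ/mol)
    (constants at 40 °C)

The forecast and the flasks part on the G entry, which with its forms counted stands at 27.6% in winter and 54.1% in autumn. Winter's E entry closes at 3.44%, where I had 3.00%. The neighbour is dusk read at 4.0 d. The decade rate 0.00899 /h gives it 0.863 decades, so I reckon its E at 13.7%. That flask stands at E 13.3%, G 18.3% and D 68.3%.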